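**Retrosynthetic overview**

1. Ring atoms are numbered C1–C10 (C2 ketone; Z alkenes C1=C10 and C3=C4 with methyls on C10 and C4; C5 carbinol; C6 lactone O-carbon; C7 carrying lactone carbons C11–C13; C8 tiglate carbon; C9 methylene). The route rests on O8 lying δ to the C2 carbonyl across the Z C1=C10 alkene of the ten-membered ring: C8–C9 is a vinylogous aldol bond, and C2, C1, C10, C9 can be stored as a 1-silyloxy-3-methylcyclobut-2-enyl ring.
2. Late stage: O8 tigloylation, sulfide oxidation and thermal elimination to the C11=C13 methylene, O5 desilylation.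
3. Key disconnection C8–C9: thermal opening of the cyclobutene (C2–C9 broken) to a silyl dienol ether, then BF3-mediated vinylogous Mukaiyama aldol onto the C8 aldehyde, closing the ten-membered ring.
4. Precursor: C2–C3 by NHK addition of a Z-alkenyl iodide to 3-methylcyclobutenone (propyne plus dichloroketene); C7–C8 by conjugate addition of lithiated 1,3-dithiane to a butenolide; C11–C13 by phenylthiomethylation.
5. Butenolide by acrylate RCM; C5 and C6 by Brown alkoxyallylboration of (Z)-3-iodo-2-methylpropenal. Ring order: butenolide (step 7), cyclobutene (step 10), ten-membered carbocycle (step 15, cyclobutene consumed).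

Key step: step 15

Assumption: the cyclobutenyl carbinol carbon C2 is formed in step 12 as both epimers and carried as the mixture (no descriptor at C2 in the SMILES), because it becomes trigonal in step 15 and the sense of ring opening is set by the silyloxy group, not by C2.

**Route**

Step 1
Reactants: 1 prop-2-yn-1-ol
Product: 3 (Z)-3-iodo-2-methylprop-2-en-1-ol, via alkenylmagnesium alkoxide 2 (not isolated)
Conditions: MeMgBr (3 equiv), CuI (cat.), THF, −20 °C to rt; I2, −20 °C; H2O
Reagents that add atoms: methylmagnesium bromide, C[Mg]Br; iodine, II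
Why: Hydroxyl-directed anti-carbomagnesiation of the propargylic alkoxide puts methyl on the internal carbon and magnesium cis to the CH2O group in a five-membered chelate, and iodinolysis with retention fixes the Z C3=C4 geometry (C5 and iodine cis).

Step 2
Reactants: 3 (Z)-3-iodo-2-methylprop-2-en-1-ol
Product: 4 (Z)-3-iodo-2-methylprop-2-enal
Conditions: MnO2, CH2Cl2, rt; used at once
Reagents that add atoms: none
Why: Allylic oxidation with MnO2 is neutral, so the Z enal should form without scrambling of the alkene.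

Step 3
Reactants: 4 (Z)-3-iodo-2-methylprop-2-enal; 5 allyl methoxymethyl ether
Product: 8 (3S,4S,5Z)-6-iodo-3-(methoxymethoxy)-5-methylhexa-1,5-dien-4-ol, via alkoxyallyllithium 6 (not isolated), via allylborane 7 (not isolated)
Conditions: 5, s-BuLi, THF, −78 °C; (+)-Ipc2BOMe [from (−)-α-pinene]; BF3·OEt2; 4, −78 °C; NaOH, H2O2
Reagents that add atoms: none
Why: Brown alkoxyallylboration: the (Z)-γ-alkoxyallylborane reacts through a chair Zimmerman–Traxler transition state to give the syn diol monoether, and the isopinocampheyl groups from (−)-α-pinene direct attack to the Re face of the aldehyde, setting C5 (S) and C6 (S).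

Step 4
Reactants: 8 (3S,4S,5Z)-6-iodo-3-(methoxymethoxy)-5-methylhexa-1,5-dien-4-ol
Product: 9 (3S,4S,5Z)-4-(tert-butyldimethylsilyloxy)-6-iodo-3-(methoxymethoxy)-5-methylhexa-1,5-diene
Conditions: TBSOTf, 2,6-lutidine, CH2Cl2, −78 to 0 °C
Reagents that add atoms: tert-butyldimethylsilyl triflate, CC(C)(C)[Si](C)(C)OS(=O)(=O)C(F)(F)F
Why: Silyl triflate with a hindered pyridine base silylates the hindered allylic C5 hydroxyl and leaves the acetal alone.

Step 5
Reactants: 9 (3S,4S,5Z)-4-(tert-butyldimethylsilyloxy)-6-iodo-3-(methoxymethoxy)-5-methylhexa-1,5-diene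
Product: 10 (3S,4S,5Z)-4-(tert-butyldimethylsilyloxy)-6-iodo-5-methylhexa-1,5-dien-3-ol
Conditions: Me2BBr, CH2Cl2, −78 °C; aq NaHCO3
Reagents that add atoms: none
Why: Lewis acid-mediated acetal cleavage by Me2BBr occurs at the acetal carbon at −78 °C, where the secondary silyl ether and the alkenyl iodide are inert, and frees the C6 hydroxyl.

Step 6
Reactants: 10 (3S,4S,5Z)-4-(tert-butyldimethylsilyloxy)-6-iodo-5-methylhexa-1,5-dien-3-ol
Product: 11 (3S,4S,5Z)-4-(tert-butyldimethylsilyloxy)-6-iodo-5-methylhexa-1,5-dien-3-yl acrylate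
Conditions: acryloyl chloride, iPr2NEt, DMAP (cat.), CH2Cl2, −20 to 0 °C
Reagents that add atoms: acryloyl chloride, C=CC(Cl)=O
Why: Acylation of the only free hydroxyl fixes O6 as the future lactone oxygen and supplies C11 and C12.

Step 7
Reactants: 11 (3S,4S,5Z)-4-(tert-butyldimethylsilyloxy)-6-iodo-5-methylhexa-1,5-dien-3-yl acrylate
Product: 12 (5S)-5-[(1S,2Z)-1-(tert-butyldimethylsilyloxy)-3-iodo-2-methylprop-2-en-1-yl]furan-2(5H)-one
Conditions: second-generation Grubbs catalyst (5 mol%), CH2Cl2, 40 °C
Reagents that add atoms: none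
Why: RCM of the acrylate onto the C7 vinyl group closes the butenolide (C7=C11), the trisubstituted iodoalkene being too hindered and electron-poor to enter metathesis.

Step 8
Reactants: 12 (5S)-5-[(1S,2Z)-1-(tert-butyldimethylsilyloxy)-3-iodo-2-methylprop-2-en-1-yl]furan-2(5H)-one; 13 1,3-dithiane
Product: 16 (4S,5S)-5-[(1S,2Z)-1-(tert-butyldimethylsilyloxy)-3-iodo-2-methylprop-2-en-1-yl]-4-(1,3-dithian-2-yl)-2-(trimethylsilyloxy)-4,5-dihydrofuran, via 2-lithio-1,3-dithiane 14 (not isolated), via lithium enolate 15 (not isolated)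
Conditions: 13, n-BuLi, THF, −30 °C; 12, THF/HMPA, −78 °C; TMSCl, −78 °C to rt; non-aqueous work-up
Reagents that add atoms: chlorotrimethylsilane, C[Si](C)(C)Cl
Why: Conjugate (Michael) addition of the soft sulfur-stabilised carbanion in the presence of HMPA occurs at C7 anti to the C6 side chain, setting C7, and O-silylation traps the enolate regiospecifically.

Step 9
Reactants: 16 silyl ketene acetal
Product: 17 (3S,4S,5S)-5-[(1S,2Z)-1-(tert-butyldimethylsilyloxy)-3-iodo-2-methylprop-2-en-1-yl]-4-(1,3-dithian-2-yl)-3-[(phenylthio)methyl]oxolan-2-one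
Conditions: PhSCH2Cl, ZnBr2 (10 mol%), CH2Cl2, rt
Reagents that add atoms: chloromethyl phenyl sulfide, ClCSc1ccccc1
Why: ZnBr2-mediated phenylthiomethylation (thionium ion alkylation of a silyl ketene acetal) occurs at C11 anti to the C7 dithiane and gives the all-trans lactone with the future methylene masked as a sulfide.

Step 10
Reactants: 18 propyne; 19 trichloroacetyl chloride
Product: 21 4,4-dichloro-3-methylcyclobut-2-en-1-one, via dichloroketene 20 (not isolated)
Conditions: Zn(Cu) couple, Et2O/DME, rt, slow addition of 19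
Reagents that add atoms: none
Why: [2+2] cycloaddition of dichloroketene, formed by zinc dechlorination of the acid chloride, to the terminal alkyne joins the ketene carbonyl carbon to the unsubstituted alkyne carbon.

Step 11
Reactants: 21 4,4-dichloro-3-methylcyclobut-2-en-1-one
Product: 22 3-methylcyclobut-2-en-1-one
Conditions: Zn, AcOH, TMEDA, EtOH, 0 °C to rt; kept cold as a solution
Reagents that add atoms: none
Why: Zinc in buffered acetic acid removes both α-chlorines reductively, and any 2,4-dichloro isomer from step 10 converges to the same enone.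

Step 12
Reactants: 17 iodo lactone; 22 3-methylcyclobut-2-en-1-one (4 equiv)
Product: 24 cyclobutenol (17 with iodine replaced by 1-hydroxy-3-methylcyclobut-2-en-1-yl; both C2 epimers), via alkenylchromium dichloride 23 (not isolated)
Conditions: CrCl2 (6 equiv), NiCl2 (2 mol%), DMSO/THF, rt
Reagents that add atoms: none
Why: NHK reaction: zerovalent nickel inserts into the C–I bond and transmetalation gives a trivalent alkenylchromium that keeps the Z geometry, ignores the lactone and adds 1,2 to the ketone, an addition normally slower than to aldehydes but helped here by the strained carbonyl flanked only by CH2 and =CH and by the excess of 22.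

Step 13
Reactants: 24 cyclobutenol
Product: 25 bis-silyl ether (tertiary O2–TBS ether of 24)
Conditions: TBSOTf, 2,6-lutidine, CH2Cl2, −78 to −20 °C
Reagents that add atoms: tert-butyldimethylsilyl triflate, CC(C)(C)[Si](C)(C)OS(=O)(=O)C(F)(F)F
Why: Silyl triflate silylation of the tertiary alcohol is fast at low temperature, and the excess hindered base prevents ionisation of the doubly allylic carbinol.

Step 14
Reactants: 25 bis-silyl ether
Product: 26 (2S,3S,4S)-2-{(1S,2Z)-1-(tert-butyldimethylsilyloxy)-3-[1-(tert-butyldimethylsilyloxy)-3-methylcyclobut-2-en-1-yl]-2-methylprop-2-en-1-yl}-5-oxo-4-[(phenylthio)methyl]oxolane-3-carbaldehyde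
Conditions: MeI, CaCO3, MeCN/H2O (9:1), rt, dark; taken on promptly
Reagents that add atoms: water, O
Why: Alkylative thioacetal hydrolysis: S-methylation turns the dithiane into a leaving group that buffered water displaces at room temperature, while the aryl sulfide is too weak a nucleophile to be methylated and the silyl ethers and cyclobutene are not touched.

Step 15
Reactants: 26 cyclobutenyl lactone aldehyde
Product: 28 (5S,6S,7R,8R,11S)-5-(tert-butyldimethylsilyloxy)-8-hydroxy-2-oxo-13-(phenylthio)germacra-1(10)Z,3Z-dien-6,12-olide, via silyloxytriene 27 (not isolated)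
Conditions: PhMe, 2,6-di-tert-butyl-4-methylpyridine (cat.), 65 °C; then CH2Cl2 (1 mM), BF3·OEt2, −78 °C, slow addition; aq NaHCO3
Reagents that add atoms: none
Why: Proposed new method: at 65 °C the 3-silyloxycyclobutene should open by conrotatory 4π cleavage of C2–C9 with the donor OSi group rotating outward and the alkenyl group inward, giving the 1-silyloxy-3-methyl-1,3-diene 27 with C3 cis to C10, and BF3·OEt2 then activates the C8 aldehyde for attack by the diene terminus C9 (vinylogous Mukaiyama aldol) with loss of the silyl group as its fluoride, so that C2 becomes the ketone and C1=C10 the new alkene. The closest known reactions are the torquoselective thermal openings of 3-alkoxy- and 3-silyloxycyclobutenes to 1-oxydienes and the Lewis acid-mediated vinylogous Mukaiyama aldol macrocyclizations of ester-derived silyl dienolates; their combination on a ketone-level dienol ether is untested. The ten-membered carbocycle closes by attack of the endocyclic diene terminus on the exocyclic C8=O (endo for the diene, exo for the carbonyl), helped by the trans lactone and the two cis alkenes, which hold C9 near C8. C8 is the only new stereocentre and is set by substrate control: the BF3-bound aldehyde should be attacked anti to the C6–O dipole (1,3-anti, open transition state) on the face the tether can reach, giving 8R, although the C7–C11 branch may oppose this. The step needs C9 rather than C1 attack, which the ring size secures (C1 attack would demand an eight-membered ring) together with the γ-preference of open Lewis acid transition states, and it needs a Z C1=C10 alkene, which follows because only the s-cis diene lets C9 reach C8. Strain release lets the opening run well below the temperature at which the cis triene, whose C4 terminus carries an inward substituent, would undergo 6π electrocyclization.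

Step 16
Reactants: 28 macrocyclic hydroxy dienone
Product: 29 (5S,6S,7R,8R,11S)-5-(tert-butyldimethylsilyloxy)-2-oxo-13-(phenylthio)-8-(tigloyloxy)germacra-1(10)Z,3Z-dien-6,12-olide
Conditions: tigloyl chloride, DMAP, pyridine, CH2Cl2, 0 °C to rt
Reagents that add atoms: (E)-2-methylbut-2-enoyl chloride, ClC(=O)/C(C)=C/C
Why: DMAP-catalysed acylation esterifies the secondary C8 alcohol with retention, and doing it promptly drains any transannular O8–C2 hemiketal and forestalls lactone migration to O8.

Step 17
Reactants: 29 tiglate sulfide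
Product: 30 sulfoxide of 29 (both epimers at sulfur)
Conditions: NaIO4, MeOH/THF/H2O, 0 °C to rt
Reagents that add atoms: sodium periodate, [Na+].[O-]I(=O)(=O)=O
Why: NaIO4 oxidises the sulfide to the sulfoxide without over-oxidation and leaves the dienone, the esters and the silyl ether alone.

Step 18
Reactants: 30 sulfoxide
Product: 31 (5S,6S,7R,8R)-5-(tert-butyldimethylsilyloxy)-2-oxo-8-(tigloyloxy)germacra-1(10)Z,3Z,11(13)-trien-6,12-olide
Conditions: PhMe, CaCO3, 100 °C
Reagents that add atoms: none
Why: Thermal syn elimination of the sulfoxide through its only β-hydrogen, C11–H, unveils the C11=C13 methylene, and the cross-conjugated dienone offers no 1,5-diene for a Cope rearrangement at this temperature.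

Step 19
Reactants: 31 silyl ether
Product: 32 (5S,6S,7R,8R)-5-hydroxy-2-oxo-8-(tigloyloxy)germacra-1(10)Z,3Z,11(13)-trien-6,12-olide (target CNP0230565.7)
Conditions: HF·pyridine, pyridine, THF, 0 °C to rt
Reagents that add atoms: none
Why: Buffered fluoride desilylation removes the C5 silyl ether under conditions too mild and non-basic to add to the methylene lactone or to move the lactone to O5.

**Compound list**

1 | prop-2-yn-1-ol | C#CCO | starting material
2 | (Z)-alkenylmagnesium alkoxide from carbomagnesiation of 1 | Br[Mg]OC/C(C)=C\[Mg]Br | intermediate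
3 | (Z)-3-iodo-2-methylprop-2-en-1-ol | OC/C(C)=C\I | intermediate
4 | (Z)-3-iodo-2-methylprop-2-enal | O=C/C(C)=C\I | intermediate
5 | allyl methoxymethyl ether | C=CCOCOC | starting material
6 | (Z)-3-(methoxymethoxy)allyllithium | [Li]C/C=C\OCOC | intermediate
7 | B-[(Z)-3-(methoxymethoxy)allyl]diisopinocampheylborane (isopinocampheyl groups from (−)-α-pinene) | COCO/C=C\CB([C@H]1C[C@H]2C[C@@H]([C@@H]1C)C2(C)C)[C@H]1C[C@H]2C[C@@H]([C@@H]1C)C2(C)C | intermediate
8 | (3S,4S,5Z)-6-iodo-3-(methoxymethoxy)-5-methylhexa-1,5-dien-4-ol | C=C[C@H](OCOC)[C@@H](O)/C(C)=C\I | intermediate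
9 | (3S,4S,5Z)-4-(tert-butyldimethylsilyloxy)-6-iodo-3-(methoxymethoxy)-5-methylhexa-1,5-diene | C=C[C@H](OCOC)[C@@H](O[Si](C)(C)C(C)(C)C)/C(C)=C\I | intermediate
10 | (3S,4S,5Z)-4-(tert-butyldimethylsilyloxy)-6-iodo-5-methylhexa-1,5-dien-3-ol | C=C[C@H](O)[C@@H](O[Si](C)(C)C(C)(C)C)/C(C)=C\I | intermediate
11 | (3S,4S,5Z)-4-(tert-butyldimethylsilyloxy)-6-iodo-5-methylhexa-1,5-dien-3-yl acrylate | C=C[C@H](OC(=O)C=C)[C@@H](O[Si](C)(C)C(C)(C)C)/C(C)=C\I | intermediate
12 | (5S)-5-[(1S,2Z)-1-(tert-butyldimethylsilyloxy)-3-iodo-2-methylprop-2-en-1-yl]furan-2(5H)-one | O=C1C=C[C@H](O1)[C@@H](O[Si](C)(C)C(C)(C)C)/C(C)=C\I | intermediate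
13 | 1,3-dithiane | C1CSCSC1 | starting material
14 | 2-lithio-1,3-dithiane | [Li]C1SCCCS1 | intermediate
15 | lithium enolate of the conjugate adduct (4,5-trans) | [Li]OC1=C[C@H](C2SCCCS2)[C@H](O1)[C@@H](O[Si](C)(C)C(C)(C)C)/C(C)=C\I | intermediate
16 | (4S,5S)-5-[(1S,2Z)-1-(tert-butyldimethylsilyloxy)-3-iodo-2-methylprop-2-en-1-yl]-4-(1,3-dithian-2-yl)-2-(trimethylsilyloxy)-4,5-dihydrofuran | C[Si](C)(C)OC1=C[C@H](C2SCCCS2)[C@H](O1)[C@@H](O[Si](C)(C)C(C)(C)C)/C(C)=C\I | intermediate
17 | (3S,4S,5S)-5-[(1S,2Z)-1-(tert-butyldimethylsilyloxy)-3-iodo-2-methylprop-2-en-1-yl]-4-(1,3-dithian-2-yl)-3-[(phenylthio)methyl]oxolan-2-one (all-trans) | C1(SCCCS1)[C@H]2[C@H](CSc3ccccc3)C(=O)O[C@@H]2[C@@H](O[Si](C)(C)C(C)(C)C)/C(C)=C\I | intermediate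
18 | propyne | CC#C | starting material
19 | trichloroacetyl chloride | ClC(=O)C(Cl)(Cl)Cl | starting material
20 | dichloroketene | ClC(Cl)=C=O | intermediate
21 | 4,4-dichloro-3-methylcyclobut-2-en-1-one | CC1=CC(=O)C1(Cl)Cl | intermediate
22 | 3-methylcyclobut-2-en-1-one | CC1=CC(=O)C1 | intermediate
23 | alkenylchromium dichloride from 17 (C3–CrCl2 in place of C3–I, Z retained) | C1(SCCCS1)[C@H]2[C@H](CSc3ccccc3)C(=O)O[C@@H]2[C@@H](O[Si](C)(C)C(C)(C)C)/C(C)=C\[Cr](Cl)Cl | intermediate
24 | cyclobutenol: 17 with iodine replaced by 1-hydroxy-3-methylcyclobut-2-en-1-yl (Z alkene; both C2 epimers) | C1(SCCCS1)[C@H]2[C@H](CSc3ccccc3)C(=O)O[C@@H]2[C@@H](O[Si](C)(C)C(C)(C)C)/C(C)=C\C4(O)C=C(C)C4 | intermediate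
25 | tertiary tert-butyldimethylsilyl ether of 24 | C1(SCCCS1)[C@H]2[C@H](CSc3ccccc3)C(=O)O[C@@H]2[C@@H](O[Si](C)(C)C(C)(C)C)/C(C)=C\C4(O[Si](C)(C)C(C)(C)C)C=C(C)C4 | intermediate
26 | (2S,3S,4S)-2-{(1S,2Z)-1-(tert-butyldimethylsilyloxy)-3-[1-(tert-butyldimethylsilyloxy)-3-methylcyclobut-2-en-1-yl]-2-methylprop-2-en-1-yl}-5-oxo-4-[(phenylthio)methyl]oxolane-3-carbaldehyde (key-step precursor; both C2 epimers) | O=C[C@H]1[C@H](CSc2ccccc2)C(=O)O[C@@H]1[C@@H](O[Si](C)(C)C(C)(C)C)/C(C)=C\C3(O[Si](C)(C)C(C)(C)C)C=C(C)C3 | intermediate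
27 | (2S,3S,4S)-2-[(1S,2Z,4E)-1,4-bis(tert-butyldimethylsilyloxy)-2,6-dimethylhepta-2,4,6-trien-1-yl]-5-oxo-4-[(phenylthio)methyl]oxolane-3-carbaldehyde | O=C[C@H]1[C@H](CSc2ccccc2)C(=O)O[C@@H]1[C@@H](O[Si](C)(C)C(C)(C)C)/C(C)=C\C(O[Si](C)(C)C(C)(C)C)=C/C(C)=C | intermediate
28 | (5S,6S,7R,8R,11S)-5-(tert-butyldimethylsilyloxy)-8-hydroxy-2-oxo-13-(phenylthio)germacra-1(10)Z,3Z-dien-6,12-olide (key-step product) | C(Sc3ccccc3)[C@@H]1C(=O)O[C@H]2[C@H]1[C@H](O)C/C(C)=C\C(=O)/C=C(/C)[C@@H]2O[Si](C)(C)C(C)(C)C | intermediate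
29 | 8-O-tiglate of 28 | C(Sc3ccccc3)[C@@H]1C(=O)O[C@H]2[C@H]1[C@H](OC(=O)/C(C)=C/C)C/C(C)=C\C(=O)/C=C(/C)[C@@H]2O[Si](C)(C)C(C)(C)C | intermediate
30 | 13-phenylsulfinyl analogue of 29 (both epimers at sulfur) | C(S(=O)c3ccccc3)[C@@H]1C(=O)O[C@H]2[C@H]1[C@H](OC(=O)/C(C)=C/C)C/C(C)=C\C(=O)/C=C(/C)[C@@H]2O[Si](C)(C)C(C)(C)C | intermediate
31 | (5S,6S,7R,8R)-5-(tert-butyldimethylsilyloxy)-2-oxo-8-(tigloyloxy)germacra-1(10)Z,3Z,11(13)-trien-6,12-olide | C=C1C(=O)O[C@H]2[C@H]1[C@H](OC(=O)/C(C)=C/C)C/C(C)=C\C(=O)/C=C(/C)[C@@H]2O[Si](C)(C)C(C)(C)C | intermediate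
32 | (5S,6S,7R,8R)-5-hydroxy-2-oxo-8-(tigloyloxy)germacra-1(10)Z,3Z,11(13)-trien-6,12-olide, CNP0230565.7 | C=C1C(=O)O[C@H]2[C@H]1[C@H](OC(=O)/C(C)=C/C)C/C(C)=C\C(=O)/C=C(/C)[C@@H]2O | target

**Step count and risks**

Total step count: 19. Longest linear sequence: 17 steps (steps 1–9 and 12–19, from prop-2-yn-1-ol); steps 10–11 form the short branch to 22.

Steps most likely to fail:

1. Step 15 (the labelled step). What may go wrong: the silyloxytriene may electrocyclize or lose its silyl group before the aldol; the aldol may run between molecules and give oligomers; C1 may compete with C9; or the aldehyde may be attacked on the wrong face. The fallback uses known chemistry and closes the ring at C1=C10 by RCM instead of at C8–C9. It sets out from 17. Hydrolysis of the dithiane (MeI, CaCO3, aqueous MeCN) should give the iodo lactone aldehyde F1. Hosomi–Sakurai addition of methallyltrimethylsilane (BF3·OEt2, CH2Cl2, −78 °C) makes the C8–C9 bond and should give the homoallylic alcohol F2. Tigloyl chloride with DMAP should give the ester F3. NHK coupling of the alkenyl iodide with acrolein (CrCl2, NiCl2 cat., DMSO) should give the dienyl carbinol F4, and Dess–Martin oxidation the divinyl ketone F5. RCM (second-generation Hoveyda–Grubbs catalyst, PhMe, 80 °C, high dilution) would join C1 to C10 with loss of ethylene and come back to the route at 29.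

2. Step 12. What may go wrong: sluggish 1,2-addition of the alkenylchromium to a ketone carbonyl, so that protodeiodination, loss of alkene geometry, or consumption of the cyclobutenone by zerovalent nickel takes over. The fallback replaces the Barbier-type chromium reagent by a preformed polar organometallic. It sets out from 17: iodine–magnesium exchange with iPrMgCl·LiCl (THF, −40 °C) gives the alkenylmagnesium chloride, which is added at −78 °C to 22 precomplexed with LaCl3·2LiCl. Work-up comes back to the route at 24. No new isolable compound is made (F0).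

3. Step 8. What may go wrong: the dithianyl anion may act as a base at C6 (γ-deprotonation followed by loss of the C5 silyloxy group) or add 1,2 to the lactone carbonyl. The fallback brings in the formyl carbon as a vinyl group through a softer cuprate. It sets out from 12. CH2=CHMgBr, CuI (cat.), TMSCl (THF, −78 °C; aqueous work-up) should add anti to the side chain and give the trans vinyl lactone F6. Lemieux–Johnson cleavage of the monosubstituted alkene (OsO4 cat., NaIO4, 2,6-lutidine, dioxane/H2O) should give the lactone aldehyde F7. Propane-1,3-dithiol with Zn(OTf)2 should give the dithianyl lactone F8. LiN(iPr)2 then TMSCl (THF, −78 °C) gives the silyl ketene acetal and comes back to the route at 16.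

**Further compounds**

F1 | step 15 | iodo lactone aldehyde (17 with the dithiane hydrolysed to CHO) | O=C[C@H]1[C@H](CSc2ccccc2)C(=O)O[C@@H]1[C@@H](O[Si](C)(C)C(C)(C)C)/C(C)=C\I
F2 | step 15 | (8R) homoallylic alcohol from methallylation of F1 | C=C(C)C[C@@H](O)[C@H]1[C@H](CSc2ccccc2)C(=O)O[C@@H]1[C@@H](O[Si](C)(C)C(C)(C)C)/C(C)=C\I
F3 | step 15 | tiglate of F2 | C=C(C)C[C@@H](OC(=O)/C(C)=C/C)[C@H]1[C@H](CSc2ccccc2)C(=O)O[C@@H]1[C@@H](O[Si](C)(C)C(C)(C)C)/C(C)=C\I
F4 | step 15 | dienyl carbinol (F3 with iodine replaced by 1-hydroxyprop-2-en-1-yl; both C2 epimers) | C=C(C)C[C@@H](OC(=O)/C(C)=C/C)[C@H]1[C@H](CSc2ccccc2)C(=O)O[C@@H]1[C@@H](O[Si](C)(C)C(C)(C)C)/C(C)=C\C(O)C=C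
F5 | step 15 | divinyl ketone from oxidation of F4 | C=C(C)C[C@@H](OC(=O)/C(C)=C/C)[C@H]1[C@H](CSc2ccccc2)C(=O)O[C@@H]1[C@@H](O[Si](C)(C)C(C)(C)C)/C(C)=C\C(=O)C=C
F0 | step 12 | none | none
F6 | step 8 | trans 4-vinyl lactone from vinyl cuprate addition to 12 | C=C[C@H]1CC(=O)O[C@@H]1[C@@H](O[Si](C)(C)C(C)(C)C)/C(C)=C\I
F7 | step 8 | trans 4-formyl lactone from cleavage of F6 | O=C[C@H]1CC(=O)O[C@@H]1[C@@H](O[Si](C)(C)C(C)(C)C)/C(C)=C\I
F8 | step 8 | trans 4-(1,3-dithian-2-yl) lactone from F7 | C1(SCCCS1)[C@H]2CC(=O)O[C@@H]2[C@@H](O[Si](C)(C)C(C)(C)C)/C(C)=C\I
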